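**Retrosynthetic overview**
1. Target ⇐ HF·pyridine desilylation of a (2S)-2-aryl-4-silyloxy-2H-chromene, the silyl enol ether of the doubly O-silylated flavanone.
2. Key disconnection C2–C1' (ring C to ring B): the O-silylated 7-hydroxychromone is turned in the flask into a (1-siloxyallyl)NiBr(BiOX) complex, a homoenolate equivalent that is nucleophilic at C2, and is joined enantioselectively to the ring B aryl bromide. Both carbons are electrophilic in the two building blocks, and the only stereocenter is made in this C–C bond formation.
3. Ring B bromide ⇐ 4-bromophenol + two molecules of prenyl bromide (double ortho C-prenylation, then O-silylation); chromone partner ⇐ 7-hydroxychromone (O-silylation).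
4. Ring order: no ring is built. Rings A and C come fused in the chromone, ring B comes from 4-bromophenol and is attached to ring C last.

Assumption: 7-hydroxychromone is bought as such. The absolute sense of induction of the nickel step cannot be predicted, so the ligand enantiomer (from phenylalaninol) that furnishes 2S is the one used, as established by the first run (chiral HPLC and optical rotation against the natural 2S series).

**Route**

Step 1
Reactants: 1 4-bromophenol; 2 prenyl bromide (1-bromo-3-methylbut-2-ene), first equivalent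
Product: 4 4-bromo-2,6-bis(3-methylbut-2-en-1-yl)phenol, via 4-bromo-2-prenylphenol 3 (not isolated)
Conditions: NaH (2.2 equiv), toluene, 0 °C → rt; then 2 (2.2 equiv in all), rt, 24 h
Reagents that add atoms: prenyl bromide (1-bromo-3-methylbut-2-ene), the second equivalent of compound 2, CC(C)=CCBr
Why: Ortho-selective C-alkylation of a sodium phenoxide in a non-polar solvent (phenolate C-prenylation through the sodium-bridged tight ion pair, SN2 at the primary carbon so the linear prenyl group results); the para position is blocked by bromine, the first molecule of 2 gives 3, and the second equivalent of NaH with a second molecule of 2 repeats the event at the other ortho carbon of 3; no stereocenter.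

Step 2
Reactants: 4 4-bromo-2,6-bis(3-methylbut-2-en-1-yl)phenol
Product: 5 tert-butyl[4-bromo-2,6-bis(3-methylbut-2-en-1-yl)phenoxy]dimethylsilane
Conditions: NaH, THF, 0 °C; TBSCl, 0 °C → rt
Reagents that add atoms: tert-butyldimethylsilyl chloride (TBSCl), CC(C)(C)[Si](C)(C)Cl
Why: O-silylation of the sodium phenoxide (silyl ether formation) removes the acidic OH that would protonate the organonickel intermediates of step 4; the ortho CH2 groups do not block attack at silicon, and the aryl bromide and the prenyl groups are inert.

Step 3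
Reactants: 6 7-hydroxychromone (7-hydroxy-4H-chromen-4-one)
Product: 7 7-[(tert-butyldimethylsilyl)oxy]-4H-chromen-4-one
Conditions: NaH, THF, 0 °C; TBSCl, 0 °C → rt
Reagents that add atoms: tert-butyldimethylsilyl chloride (TBSCl), CC(C)(C)[Si](C)(C)Cl
Why: O-silylation of the acidic 7-OH (silyl ether formation) gives a soluble, aprotic chromone for step 4; the vinylogous ester is not touched.

Step 4
Reactants: 7 7-[(tert-butyldimethylsilyl)oxy]-4H-chromen-4-one; 5 tert-butyl[4-bromo-2,6-bis(3-methylbut-2-en-1-yl)phenoxy]dimethylsilane
Product: 8 (2S)-7-[(tert-butyldimethylsilyl)oxy]-2-{4-[(tert-butyldimethylsilyl)oxy]-3,5-bis(3-methylbut-2-en-1-yl)phenyl}-4-[(triethylsilyl)oxy]-2H-chromene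
Conditions: NiBr2(dme) (10 mol%), 4,4'-dibenzyl-4,4',5,5'-tetrahydro-2,2'-bioxazole [Bn-BiOX] (12 mol%; the antipode that gives the 2S enol ether), Mn powder (3 equiv), Et3SiCl (1.5 equiv), 5 (1.3 equiv), DMA, rt, exclusion of light
Reagents that add atoms: chlorotriethylsilane (Et3SiCl), CC[Si](Cl)(CC)CC
Why: Proposed new method: zerovalent nickel (from NiBr2(dme), BiOX and Mn) binds the C2=C3 bond of 7 and O-silylation by Et3SiCl turns the chromone into the η3-allyl complex (4-Et3SiO-chromen-2-yl)NiBr(BiOX), a 1-siloxyallyl nickel homoenolate equivalent in which C2, normally the electrophilic β-carbon, is the nucleophilic terminus; after reduction by Mn to the monovalent allyl complex it takes up the aryl bromide 5 by oxidative addition and the trivalent (allyl)(aryl)nickel species reductively eliminates at C2, the unhindered terminus remote from the OSiEt3 carbon, so two carbons that are both electrophilic in the starting materials are joined without an arylmetal reagent, and the C2 stereocenter is set in this C–C bond-forming reductive elimination by the C2-symmetric bis(oxazoline) on nickel, the two faces of the planar chromenyl fragment exchanging through the metal before the enantio-determining step (enantioconvergent); the closest known reaction types are the racemic nickel-catalysed reductive conjugate arylation of enones with aryl halides, Mn and chlorosilanes (cross-electrophile coupling giving silyl enol ethers), enantioselective nickel-catalysed reductive cross-electrophile couplings with bis(oxazoline) ligands, and enantioselective nickel-catalysed arylation of benzopyrylium ions.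

Step 5
Reactants: 8 (2S)-7-[(tert-butyldimethylsilyl)oxy]-2-{4-[(tert-butyldimethylsilyl)oxy]-3,5-bis(3-methylbut-2-en-1-yl)phenyl}-4-[(triethylsilyl)oxy]-2H-chromene
Product: 11 (2S)-7-hydroxy-2-[4-hydroxy-3,5-bis(3-methylbut-2-en-1-yl)phenyl]-2,3-dihydro-4H-chromen-4-one, via bis-TBS flavanone 9 (not isolated), via 4'-O-TBS flavanone 10 (not isolated)
Conditions: HF·pyridine, pyridine, THF, 0 °C → rt
Reagents that add atoms: none
Why: Fluoride-mediated desilylation under mildly acidic conditions cleaves the silyl enol ether to the ketone 9 and then the two aryl silyl ethers (the unhindered 7-O first, the flanked 4'-O last); C2 is not involved and, with no base present, the ring opening to the chalcone that racemises 4'-hydroxyflavanones is avoided, while pyridine-buffered HF does not cyclise the ortho-prenylphenol.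

**Compound list**
1 | 4-bromophenol | Oc1ccc(Br)cc1 | starting material
2 | prenyl bromide (1-bromo-3-methylbut-2-ene) | CC(C)=CCBr | starting material
3 | 4-bromo-2-(3-methylbut-2-en-1-yl)phenol | CC(C)=CCc1cc(Br)ccc1O | intermediate
4 | 4-bromo-2,6-bis(3-methylbut-2-en-1-yl)phenol | CC(C)=CCc1cc(Br)cc(CC=C(C)C)c1O | intermediate
5 | tert-butyl[4-bromo-2,6-bis(3-methylbut-2-en-1-yl)phenoxy]dimethylsilane | CC(C)=CCc1cc(Br)cc(CC=C(C)C)c1O[Si](C)(C)C(C)(C)C | intermediate
6 | 7-hydroxychromone (7-hydroxy-4H-chromen-4-one) | O=c1ccoc2cc(O)ccc12 | starting material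
7 | 7-[(tert-butyldimethylsilyl)oxy]-4H-chromen-4-one | O=c1ccoc2cc(O[Si](C)(C)C(C)(C)C)ccc12 | intermediate
8 | (2S)-7-[(tert-butyldimethylsilyl)oxy]-2-{4-[(tert-butyldimethylsilyl)oxy]-3,5-bis(3-methylbut-2-en-1-yl)phenyl}-4-[(triethylsilyl)oxy]-2H-chromene | CC(C)=CCc1cc([C@@H]2C=C(O[Si](CC)(CC)CC)c3ccc(O[Si](C)(C)C(C)(C)C)cc3O2)cc(CC=C(C)C)c1O[Si](C)(C)C(C)(C)C | intermediate
9 | (2S)-7-[(tert-butyldimethylsilyl)oxy]-2-{4-[(tert-butyldimethylsilyl)oxy]-3,5-bis(3-methylbut-2-en-1-yl)phenyl}-2,3-dihydro-4H-chromen-4-one | CC(C)=CCc1cc([C@@H]2CC(=O)c3ccc(O[Si](C)(C)C(C)(C)C)cc3O2)cc(CC=C(C)C)c1O[Si](C)(C)C(C)(C)C | intermediate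
10 | (2S)-2-{4-[(tert-butyldimethylsilyl)oxy]-3,5-bis(3-methylbut-2-en-1-yl)phenyl}-7-hydroxy-2,3-dihydro-4H-chromen-4-one | CC(C)=CCc1cc([C@@H]2CC(=O)c3ccc(O)cc3O2)cc(CC=C(C)C)c1O[Si](C)(C)C(C)(C)C | intermediate
11 | (2S)-7-hydroxy-2-[4-hydroxy-3,5-bis(3-methylbut-2-en-1-yl)phenyl]-2,3-dihydro-4H-chromen-4-one | CC(C)=CCc1cc([C@@H]2CC(=O)c3ccc(O)cc3O2)cc(CC=C(C)C)c1O | target

**Step count**
Total steps: 5. Longest linear sequence: 4 (steps 1, 2, 4, 5); step 3 is the one-step side branch.

**Steps most likely to fail**

Step 4 (the nickel-mediated union). The vinylogous-ester chromone may be too electron-rich to be activated by zerovalent nickel and Et3SiCl. Reductive dimerisation of 7 and hydrodehalogenation or homocoupling of 5 compete. The level and sense of enantioselectivity are unknown. The fallback sets out from 7 and 5 and comes back at 9. It keeps the same reversed-polarity bond formation but separates it from stereocontrol. The coupling is run in its precedented racemic form (NiBr2(dme), 2,9-dimethyl-1,10-phenanthroline, Mn, Et3SiCl, DMF, 40 °C) to give the racemic silyl enol ether F1, which is not isolated. Work-up with aqueous citric acid in THF hydrolyses only the enol ether and gives the racemic bis-TBS flavanone F2. Preparative chiral SFC on amylose tris(3,5-dimethylphenylcarbamate) then gives 9 and the (2R)-bis-TBS flavanone F3. F3 is returned to F2 with DBU in toluene (ring opening to the chalcone and reclosure) and recycled. Compound 9 goes on to 11 under the step 5 conditions.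

Step 1 (double C-prenylation). O-alkylation, geminal dialkylation at one ortho carbon and chroman formation can leave a low yield of 4 that is hard to separate from 3. The fallback sets out from 1 and comes back at 5, bypassing 3 and 4. Iodination of 1 (I2, NaHCO3, aqueous MeOH) gives 4-bromo-2,6-diiodophenol F4. O-silylation (NaH, TBSCl, THF) gives (4-bromo-2,6-diiodophenoxy)(tert-butyl)dimethylsilane F5. A twofold Stille coupling with tributyl(3-methylbut-2-en-1-yl)stannane (Pd(PPh3)4, DMF, 70 °C) uses the faster oxidative addition of the two C–I bonds over the C–Br bond and delivers 5 with the linear prenyl groups.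

Step 3 (silyl ether of the acidic 7-OH). This is the most labile protecting group carried into the halide-rich, Lewis-acidic medium of step 4, and it may not survive isolation or the coupling. The fallback sets out from 6 and comes back at 9 without isolating a protected chromone. Compound 6 is deprotonated with NaH (1 equiv) in THF and treated with TBSOTf (2.05 equiv). Silylation of the phenoxide (through 7 in the flask) and then of the carbonyl oxygen gives a solution of 4,7-bis[(tert-butyldimethylsilyl)oxy]chromenylium triflate F6, a pre-formed pyrylium electrophile. This solution is added to 5, NiBr2(dme), Bn-BiOX (the enantiomer that delivers the 2S product) and Mn in DMA with no chlorosilane. Zerovalent nickel adds to C2 of the cation to give the same type of siloxyallyl complex, and coupling gives the (2S)-tris-TBS enol ether F7. HF·pyridine as in step 5 takes F7 through 9 to 11.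

**Further compounds**
F1 | step 4 | racemic 7-[(tert-butyldimethylsilyl)oxy]-2-{4-[(tert-butyldimethylsilyl)oxy]-3,5-bis(3-methylbut-2-en-1-yl)phenyl}-4-[(triethylsilyl)oxy]-2H-chromene | CC(C)=CCc1cc(C2C=C(O[Si](CC)(CC)CC)c3ccc(O[Si](C)(C)C(C)(C)C)cc3O2)cc(CC=C(C)C)c1O[Si](C)(C)C(C)(C)C
F2 | step 4 | racemic 7-[(tert-butyldimethylsilyl)oxy]-2-{4-[(tert-butyldimethylsilyl)oxy]-3,5-bis(3-methylbut-2-en-1-yl)phenyl}-2,3-dihydro-4H-chromen-4-one | CC(C)=CCc1cc(C2CC(=O)c3ccc(O[Si](C)(C)C(C)(C)C)cc3O2)cc(CC=C(C)C)c1O[Si](C)(C)C(C)(C)C
F3 | step 4 | (2R)-7-[(tert-butyldimethylsilyl)oxy]-2-{4-[(tert-butyldimethylsilyl)oxy]-3,5-bis(3-methylbut-2-en-1-yl)phenyl}-2,3-dihydro-4H-chromen-4-one | CC(C)=CCc1cc([C@H]2CC(=O)c3ccc(O[Si](C)(C)C(C)(C)C)cc3O2)cc(CC=C(C)C)c1O[Si](C)(C)C(C)(C)C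
F4 | step 1 | 4-bromo-2,6-diiodophenol | Oc1c(I)cc(Br)cc1I
F5 | step 1 | (4-bromo-2,6-diiodophenoxy)(tert-butyl)dimethylsilane | CC(C)(C)[Si](C)(C)Oc1c(I)cc(Br)cc1I
F6 | step 3 | 4,7-bis[(tert-butyldimethylsilyl)oxy]chromenylium triflate | CC(C)(C)[Si](C)(C)Oc1cc[o+]c2cc(O[Si](C)(C)C(C)(C)C)ccc12.[O-]S(=O)(=O)C(F)(F)F
F7 | step 3 | (2S)-4,7-bis[(tert-butyldimethylsilyl)oxy]-2-{4-[(tert-butyldimethylsilyl)oxy]-3,5-bis(3-methylbut-2-en-1-yl)phenyl}-2H-chromene | CC(C)=CCc1cc([C@@H]2C=C(O[Si](C)(C)C(C)(C)C)c3ccc(O[Si](C)(C)C(C)(C)C)cc3O2)cc(CC=C(C)C)c1O[Si](C)(C)C(C)(C)C
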